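**Strategy.** The acid chain is numbered from the carboxyl carbon C1 to C9 on chroman C2. Everything rests on C4–C5, the central σ-bond of the 1,5-diene C2=C3–C4–C5–C6=C7 outside the chroman ring. An angelate ester of the (E)-allylic alcohol that carries the finished (R)-chroman is enolised; an Ireland–Claisen shift makes a temporary C2–C7 bond and the following Cope shift exchanges it for C4–C5. One operation thus joins the five-carbon acid unit to the chroman fragment and sets the 2Z and 6E alkenes through chair transition states. The chroman itself comes from (R)-linalool by B-alkyl Suzuki coupling and Pd-catalysed aryl ether closure.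

Key step: step 7

Remark: commercial (R)-(−)-linalool of high enantiomeric purity is assumed. Its carbinol C–O bond is never broken, so its spatial arrangement becomes that of chroman C2; where the CIP letter of an intermediate differs (5, F1, F2, F7) only the ranking of the substituents has changed.

**Step 1**
Reactants: 1 3-bromo-5-methylphenol
Product: 2 3-bromo-4-iodo-5-methylphenol
Conditions: NIS (1.05 equiv), p-TsOH·H2O (10 mol%), MeCN, 0 °C → rt
Reagents that add atoms: N-iodosuccinimide, O=C1CCC(=O)N1I
Why: Electrophilic aromatic iodination under NIS/acid, in which the hydroxyl group directs iodine to its para position C4, the carbon flanked by Br and CH3 that later carries the alkyl chain.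

**Step 2**
Reactants: 2 3-bromo-4-iodo-5-methylphenol
Product: 3 1-bromo-2-iodo-5-(methoxymethoxy)-3-methylbenzene
Conditions: NaH, THF/DMF, 0 °C; MOMCl, 0 °C → rt
Reagents that add atoms: chloromethyl methyl ether, COCCl
Why: Williamson-type O-alkylation of the sodium phenoxide gives the MOM ether, which should survive the borane, bases, Pd, SeO2, LDA and heat of the later steps and leave under mild acid.

**Step 3**
Reactants: 4 (R)-(−)-linalool; 3 1-bromo-2-iodo-5-(methoxymethoxy)-3-methylbenzene
Product: 6 (3R)-1-[2-bromo-4-(methoxymethoxy)-6-methylphenyl]-3,7-dimethyloct-6-en-3-ol, via B-alkyl-9-BBN adduct 5 (not isolated)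
Conditions: 9-BBN-H (1.5 equiv), THF, 0 °C → rt; then 3, PdCl2(dppf)·CH2Cl2 (5 mol%), AsPh3, Cs2CO3, DMF/H2O, 50 °C
Reagents that add atoms: none
Why: Anti-Markovnikov hydroboration by 9-BBN should occur only at the monosubstituted alkene, and the B-alkyl Suzuki–Miyaura coupling should take place at C–I (oxidative addition far faster than at C–Br), leaving the carbinol stereocentre untouched.

**Step 4**
Reactants: 6 (3R)-1-[2-bromo-4-(methoxymethoxy)-6-methylphenyl]-3,7-dimethyloct-6-en-3-ol
Product: 7 (2R)-7-(methoxymethoxy)-2,5-dimethyl-2-(4-methylpent-3-en-1-yl)chromane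
Conditions: Pd(OAc)2 (3 mol%), 2-(di-tert-butylphosphino)-1,1'-binaphthyl (4 mol%), Cs2CO3, toluene, 80 °C
Reagents that add atoms: none
Why: Buchwald-type Pd-catalysed intramolecular C–O coupling of the tertiary alkoxide (no β-hydrogen) closes the six-membered ring by forming the aryl–O bond, so the carbinol carbon keeps its arrangement and becomes (R)-C2.

**Step 5**
Reactants: 7 (2R)-7-(methoxymethoxy)-2,5-dimethyl-2-(4-methylpent-3-en-1-yl)chromane
Product: 8 (2E)-5-[(2R)-7-(methoxymethoxy)-2,5-dimethylchroman-2-yl]-2-methylpent-2-en-1-ol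
Conditions: SeO2 (0.3 equiv), t-BuOOH (3 equiv), salicylic acid (10 mol%), CH2Cl2, rt
Reagents that add atoms: selenium dioxide, O=[Se]=O (catalytic oxygen carrier); tert-butyl hydroperoxide, CC(C)(C)OO (terminal oxidant)
Why: Sharpless catalytic SeO2 allylic oxidation (ene reaction, then [2,3]-shift) should attack the only alkene at its (E)-methyl group and give the (E)-allylic alcohol.

**Step 6**
Reactants: 9 angelic acid; 8 (2E)-5-[(2R)-7-(methoxymethoxy)-2,5-dimethylchroman-2-yl]-2-methylpent-2-en-1-ol
Product: 11 (2E)-5-[(2R)-7-(methoxymethoxy)-2,5-dimethylchroman-2-yl]-2-methylpent-2-en-1-yl (2Z)-2-methylbut-2-enoate, via mixed anhydride 10 (not isolated)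
Conditions: 9, 2,4,6-trichlorobenzoyl chloride, Et3N, toluene, rt; then 8, toluene, 80 °C
Reagents that add atoms: none
Why: Yamaguchi mixed-anhydride esterification run without DMAP, in which the primary alcohol attacks the unhindered angeloyl carbonyl and the (Z)-geometry of the angelate is expected to be kept.

**Step 7**
Reactants: 11 (2E)-5-[(2R)-7-(methoxymethoxy)-2,5-dimethylchroman-2-yl]-2-methylpent-2-en-1-yl (2Z)-2-methylbut-2-enoate
Product: 15 (2Z,6E)-9-[(2R)-7-(methoxymethoxy)-2,5-dimethylchroman-2-yl]-2,6-dimethylnona-2,6-dienoic acid, via silyl ketene acetal 12 (not isolated), via Claisen silyl ester 13 (not isolated), via Cope silyl ester 14 (not isolated)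
Conditions: LDA (1.2 equiv), THF, −78 °C; TMSCl/Et3N, −78 → 50 °C; volatiles removed, toluene, 130 °C (sealed tube); 1 M aq. citric acid/THF work-up
Reagents that add atoms: none
Why: LDA bound to the carbonyl of the s-cis angelate removes a proton from the proximal (Z)-γ-methyl group, and O-silylation traps the dienolate as the (1Z)-silyl ketene acetal 12 (OSiMe3 cis to the new vinyl group). Chair Ireland–Claisen [3,3] shift of 12, with that vinyl group and the C8 chain of the (E)-allyl unit pseudo-equatorial, forms the temporary C2–C7 bond and gives 13 with the 2S*,3R* relative configuration at its two transient stereocentres (both absolute senses form, which is of no consequence). In 13 the 1,5-diene C4=C3–C2–C7–C6=C5 undergoes a Cope [3,3] shift through the chair that this relative configuration allows with the chain and the C2 methyl group equatorial and only the silyl carboxylate axial, so that C4–C5 forms, C2–C7 breaks and the two transient stereocentres are converted into the 2Z and 6E alkenes (the other chair would need chain and methyl axial). The double allylic inversion amounts to γ-allylation of the dienolate with an untransposed allyl unit, the ester counterpart of the Claisen–Cope sequence known from the industrial citral process and from dienolate Ireland–Claisen/Cope chemistry, and it is driven by conjugation of C2=C3 with the carboxyl group and relief of the quaternary–tertiary congestion in 13. No ring is closed and no stereocentre is left by this step; the selectivity it needs is alkene geometry (2Z, 6E) and γ- over α-attachment, secured by the kinetic ketene acetal geometry, the two chair transition states and the thermodynamic bias of the Cope step. Mild aqueous acid on work-up hydrolyses silyl ester 14 to acid 15.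

**Step 8**
Reactants: 15 (2Z,6E)-9-[(2R)-7-(methoxymethoxy)-2,5-dimethylchroman-2-yl]-2,6-dimethylnona-2,6-dienoic acid
Product: 16 (2Z,6E)-9-[(2R)-7-hydroxy-2,5-dimethylchroman-2-yl]-2,6-dimethylnona-2,6-dienoic acid
Conditions: 3 M aq. HCl, THF, 40 °C
Reagents that add atoms: none
Why: Acid-catalysed hydrolysis of the aryl MOM acetal in a non-alcoholic medium (so the acid is not esterified) should free the phenol without touching the chroman ether or the two alkenes.

**Compound list**
1 | 3-bromo-5-methylphenol | Cc1cc(O)cc(Br)c1 | starting material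
2 | 3-bromo-4-iodo-5-methylphenol | Cc1cc(O)cc(Br)c1I | intermediate
3 | 1-bromo-2-iodo-5-(methoxymethoxy)-3-methylbenzene | COCOc1cc(C)c(I)c(Br)c1 | intermediate
4 | (R)-(−)-linalool, (3R)-3,7-dimethylocta-1,6-dien-3-ol | C=C[C@](C)(O)CCC=C(C)C | starting material
5 | (3S)-1-(9-borabicyclo[3.3.1]nonan-9-yl)-3,7-dimethyloct-6-en-3-ol (B-alkyl-9-BBN adduct, same spatial arrangement as 4) | CC(C)=CCC[C@@](C)(O)CCB1C2CCCC1CCC2 | intermediate (not isolated)
6 | (3R)-1-[2-bromo-4-(methoxymethoxy)-6-methylphenyl]-3,7-dimethyloct-6-en-3-ol | CC(C)=CCC[C@@](C)(O)CCc1c(C)cc(OCOC)cc1Br | intermediate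
7 | (2R)-7-(methoxymethoxy)-2,5-dimethyl-2-(4-methylpent-3-en-1-yl)chromane | CC(C)=CCC[C@]1(C)CCc2c(C)cc(OCOC)cc2O1 | intermediate
8 | (2E)-5-[(2R)-7-(methoxymethoxy)-2,5-dimethylchroman-2-yl]-2-methylpent-2-en-1-ol | OC/C(C)=C/CC[C@]1(C)CCc2c(C)cc(OCOC)cc2O1 | intermediate
9 | angelic acid, (2Z)-2-methylbut-2-enoic acid | C/C=C(/C)C(=O)O | starting material
10 | (2Z)-2-methylbut-2-enoic 2,4,6-trichlorobenzoic anhydride (mixed anhydride) | C/C=C(/C)C(=O)OC(=O)c1c(Cl)cc(Cl)cc1Cl | intermediate (not isolated)
11 | (2E)-5-[(2R)-7-(methoxymethoxy)-2,5-dimethylchroman-2-yl]-2-methylpent-2-en-1-yl (2Z)-2-methylbut-2-enoate | C/C=C(/C)C(=O)OC/C(C)=C/CC[C@]1(C)CCc2c(C)cc(OCOC)cc2O1 | intermediate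
12 | (1Z)-1-{[(2E)-5-[(2R)-7-(methoxymethoxy)-2,5-dimethylchroman-2-yl]-2-methylpent-2-en-1-yl]oxy}-2-methyl-1-(trimethylsilyloxy)buta-1,3-diene (silyl ketene acetal) | C=C/C(C)=C(\O[Si](C)(C)C)OC/C(C)=C/CC[C@]1(C)CCc2c(C)cc(OCOC)cc2O1 | intermediate (not isolated)
13 | trimethylsilyl (2S*,3R*)-2-ethenyl-3-{2-[(2R)-7-(methoxymethoxy)-2,5-dimethylchroman-2-yl]ethyl}-2,4-dimethylpent-4-enoate (Claisen silyl ester; the 2S,3R isomer is drawn, the 2R,3S isomer forms alongside) | C=C[C@](C)(C(=O)O[Si](C)(C)C)[C@H](CC[C@]1(C)CCc2c(C)cc(OCOC)cc2O1)C(C)=C | intermediate (not isolated)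
14 | trimethylsilyl (2Z,6E)-9-[(2R)-7-(methoxymethoxy)-2,5-dimethylchroman-2-yl]-2,6-dimethylnona-2,6-dienoate (Cope silyl ester) | C/C(=C/CC/C(C)=C/CC[C@]1(C)CCc2c(C)cc(OCOC)cc2O1)C(=O)O[Si](C)(C)C | intermediate (not isolated)
15 | (2Z,6E)-9-[(2R)-7-(methoxymethoxy)-2,5-dimethylchroman-2-yl]-2,6-dimethylnona-2,6-dienoic acid | C/C(=C/CC/C(C)=C/CC[C@]1(C)CCc2c(C)cc(OCOC)cc2O1)C(=O)O | intermediate
16 | (2Z,6E)-9-[(2R)-7-hydroxy-2,5-dimethylchroman-2-yl]-2,6-dimethylnona-2,6-dienoic acid | C/C(=C/CC/C(C)=C/CC[C@]1(C)CCc2c(C)cc(O)cc2O1)C(=O)O | target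

**Step count.** Total: 8 steps. Longest linear sequence: 8 steps (1 → 2 → 3 → 6 → 7 → 8 → 11 → 15 → 16); 4 and 9 are commercial and enter directly.

**Steps most likely to fail**

1. Step 7. The geometric relay may leak: the ketene acetal geometry may scramble, the Claisen shift may pass in part through a boat, or the Cope shift may use the chair with the chain axial. Any of these would give 2E or 6Z isomers that are hard to separate; γ-deprotonation may also be incomplete. The fallback sets out from 7 and returns at 15, and forms the same C4–C5 bond by a different sigmatropic step. Epoxidation of 7 (mCPBA, NaHCO3, CH2Cl2, 0 °C) would give the trisubstituted epoxide F1. Al(OiPr)3 in refluxing toluene would isomerise it to the isopropenyl carbinol F2. Johnson–Claisen rearrangement (MeC(OEt)3, cat. EtCO2H, 140 °C) should give the (E)-γ,δ-unsaturated ethyl ester F3, the 6E alkene being set by the chair with the chain equatorial. DIBAL-H (CH2Cl2, −78 °C) would give the aldehyde F4. Still–Gennari olefination with ethyl 2-[bis(2,2,2-trifluoroethoxy)phosphoryl]propanoate (KHMDS, 18-crown-6, THF, −78 °C) should give the (2Z,6E)-ethyl ester F5. LiOH (THF/MeOH/H2O, 40 °C) would then give acid 15.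

2. Step 3. Transmetalation at the doubly ortho-substituted aryl–Pd may be slow, so that protodeboronation or β-hydride elimination of the alkylborane, or reaction at C–Br, competes. The fallback sets out from 3 and 4 and returns at 6. Heck arylation of the vinyl group of 4 with 3 (Pd(OAc)2, n-Bu4NCl, NaHCO3, DMF, 60 °C) should give the (E)-styrenyl tertiary alcohol F6. Diimide reduction (2-nitrobenzenesulfonyl hydrazide, Et3N, CH2Cl2, rt) should then saturate the disubstituted alkene in preference to the trisubstituted one and give 6.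

3. Step 5. Conversion may stall, the alcohol may be over-oxidised to the enal, and the electron-rich chroman may be attacked oxidatively. The fallback sets out from 7 and returns at 8. Oxidative cleavage of the alkene (OsO4 cat., NaIO4, 2,6-lutidine, dioxane/H2O) would give the aldehyde F7. Wittig reaction with ethyl 2-(triphenylphosphoranylidene)propanoate (toluene, 80 °C) should give the (E)-enoate F8. DIBAL-H (CH2Cl2, −78 °C) would reduce it to 8.

**Further compounds**
F1 | step 7 | (2S)-2-[2-(3,3-dimethyloxiran-2-yl)ethyl]-7-(methoxymethoxy)-2,5-dimethylchromane (epimers at the oxirane carbon) | CC1(C)OC1CC[C@]2(C)CCc3c(C)cc(OCOC)cc3O2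
F2 | step 7 | 5-[(2S)-7-(methoxymethoxy)-2,5-dimethylchroman-2-yl]-2-methylpent-1-en-3-ol (epimers at the carbinol carbon) | C=C(C)C(O)CC[C@]1(C)CCc2c(C)cc(OCOC)cc2O1
F3 | step 7 | ethyl (4E)-7-[(2R)-7-(methoxymethoxy)-2,5-dimethylchroman-2-yl]-4-methylhept-4-enoate | CCOC(=O)CC/C(C)=C/CC[C@]1(C)CCc2c(C)cc(OCOC)cc2O1
F4 | step 7 | (4E)-7-[(2R)-7-(methoxymethoxy)-2,5-dimethylchroman-2-yl]-4-methylhept-4-enal | O=CCC/C(C)=C/CC[C@]1(C)CCc2c(C)cc(OCOC)cc2O1
F5 | step 7 | ethyl (2Z,6E)-9-[(2R)-7-(methoxymethoxy)-2,5-dimethylchroman-2-yl]-2,6-dimethylnona-2,6-dienoate | CCOC(=O)/C(C)=C\CC/C(C)=C/CC[C@]1(C)CCc2c(C)cc(OCOC)cc2O1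
F6 | step 3 | (1E,3R)-1-[2-bromo-4-(methoxymethoxy)-6-methylphenyl]-3,7-dimethylocta-1,6-dien-3-ol | CC(C)=CCC[C@@](C)(O)/C=C/c1c(C)cc(OCOC)cc1Br
F7 | step 5 | 3-[(2S)-7-(methoxymethoxy)-2,5-dimethylchroman-2-yl]propanal | O=CCC[C@]1(C)CCc2c(C)cc(OCOC)cc2O1
F8 | step 5 | ethyl (2E)-5-[(2R)-7-(methoxymethoxy)-2,5-dimethylchroman-2-yl]-2-methylpent-2-enoate | CCOC(=O)/C(C)=C/CC[C@]1(C)CCc2c(C)cc(OCOC)cc2O1
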